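**Strategy.** The route cuts the unbranched (CH2)13 tether (C7–C19) that links the C5≡C6 alkyne to C2 of the furan ring at its C10–C11 CH2–CH2 bond. This bond is remote from every functional group and carries no stereochemistry. A copper-catalysed sp3–sp3 coupling of the Grignard reagent from 2-(9-bromononyl)furan with the chloromagnesium salt of 10-bromodec-5-ynoic acid should form it and deliver the free acid directly in the last step, leaving alkyne, furan and carboxylate untouched. Each coupling partner is made in one step: furan plus 1,9-dibromononane, and hex-5-ynoic acid dianion plus 1,4-dibromobutane.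

Key step: step 3

Remark: the target has no stereocentre and no C=C geometry. Carboxylate salts present before the acidic work-up are regarded as the salt form of the acid named as product and carry no number of their own.

**Step 1**
Reactants: 1 furan; 2 1,9-dibromononane
Product: 4 2-(9-bromononyl)furan, via 2-furyllithium 3 (not isolated)
Conditions: 1 (1.2 equiv), n-BuLi (1.0 equiv), THF, −78 → 0 °C; then 2 (3 equiv), THF, −78 °C → rt
Reagents that add atoms: none
Why: α-Lithiation of furan at C2 followed by SN2 alkylation of the heteroaryllithium at a primary bromide; the excess of dibromide should suppress double substitution and is recoverable.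

**Step 2**
Reactants: 5 hex-5-ynoic acid; 6 1,4-dibromobutane
Product: 8 10-bromodec-5-ynoic acid, via dilithio hex-5-ynoate dianion 7 (not isolated)
Conditions: n-BuLi (2.05 equiv), THF/HMPA, −78 → 0 °C; then 6 (4 equiv) in one portion, −78 °C → rt; cold 1 M HCl
Reagents that add atoms: none
Why: Acetylide alkylation of the carboxylate–acetylide dianion, which should react at the far more nucleophilic sp carbon; excess dibromide limits bis-alkylation, and the acid product is separable from neutral dibromide by base extraction.

**Step 3**
Reactants: 4 2-(9-bromononyl)furan; 8 10-bromodec-5-ynoic acid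
Product: 11 19-(furan-2-yl)nonadec-5-ynoic acid, via [9-(furan-2-yl)nonyl]magnesium bromide 9 (not isolated), via chloromagnesium 10-bromodec-5-ynoate 10 (not isolated)
Conditions: 4 (1.4 equiv), Mg, THF, 40 °C → 9; 8, MeMgCl (1.0 equiv), THF, −20 °C → 10; 9 added slowly to 10 + Li2CuCl4 (3 mol%), THF/NMP, −20 → 0 °C; cold 1 M HCl
Reagents that add atoms: none
Why: Transmetalation of Grignard reagent 9 to copper gives a cuprate-type Cu(I) species that displaces the primary bromide at C10 of carboxylate 10 in an SN2-like oxidative addition, and reductive elimination from the resulting dialkyl-Cu(III) forms the C10–C11 bond and regenerates the catalyst. The closest known reaction type is the copper-catalysed (Li2CuCl4, Kochi-type) coupling of alkyl Grignard reagents with primary alkyl bromides, including its variant on halomagnesium salts of ω-bromo carboxylic acids. No ring is closed and no stereocentre is created, so only chemoselectivity matters. Substitution at C–Br must beat addition to the carboxyl group, which is secured by prior conversion of the acid into the non-electrophilic magnesium carboxylate and by working at or below 0 °C. The unactivated internal C5≡C6 alkyne should not undergo carbocupration under these conditions, and the 2-alkylfuran offers no site that a Grignard reagent attacks. Homocoupling of 9 is limited by its slow addition to the electrophile/catalyst mixture, and the neutral by-products are removable from the acid product by extraction.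

**Compound list**
1 | furan | c1ccoc1 | starting material
2 | 1,9-dibromononane | BrCCCCCCCCCBr | starting material
3 | 2-furyllithium | [Li]c1ccco1 | intermediate
4 | 2-(9-bromononyl)furan | BrCCCCCCCCCc1ccco1 | intermediate
5 | hex-5-ynoic acid | OC(=O)CCCC#C | starting material
6 | 1,4-dibromobutane | BrCCCCBr | starting material
7 | dilithio hex-5-ynoate dianion (lithium carboxylate, lithium acetylide) | [Li]OC(=O)CCCC#C[Li] | intermediate
8 | 10-bromodec-5-ynoic acid | OC(=O)CCCC#CCCCCBr | intermediate
9 | [9-(furan-2-yl)nonyl]magnesium bromide | Br[Mg]CCCCCCCCCc1ccco1 | intermediate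
10 | chloromagnesium 10-bromodec-5-ynoate | Cl[Mg]OC(=O)CCCC#CCCCCBr | intermediate
11 | 19-(furan-2-yl)nonadec-5-ynoic acid | O=C(O)CCCC#CCCCCCCCCCCCCCc1ccco1 | target

**Total step count:** 3
**Longest linear sequence:** 2 steps (step 1 → step 3, or step 2 → step 3)

**Steps most likely to fail**

Step 3 (key step). The cross-coupling may stall because the magnesium carboxylate aggregates or dissolves poorly at low temperature, so that Wurtz-type homocoupling and protonation of the Grignard reagent overtake it. The fallback sets out from 4 and 8 and comes back at 11. Acid 8 is esterified (MeOH, cat. H2SO4, rt) to methyl 10-bromodec-5-ynoate F1. Bromide 4 is converted with activated zinc dust (cat. I2, DMA, 70 °C) into [9-(furan-2-yl)nonyl]zinc bromide F2. A Pd-PEPPSI-IPr-catalysed alkyl–alkyl Negishi coupling of F2 with F1 (LiBr, THF/NMP, rt) should give methyl 19-(furan-2-yl)nonadec-5-ynoate F3. Saponification (LiOH, THF/H2O, rt; careful acidification with cold dilute HCl) should return 11.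

Step 2. Two acetylide units may substitute both ends of the dibromide, and the lithium carboxylate may be O-alkylated in the dipolar medium, consuming the dianion and complicating isolation. The fallback sets out from 5 (dianion 7 formed as before) and comes back at 11. Alkylation with 1-bromo-4-chlorobutane (ClCCCCBr, 1.1 equiv; the chloride end should be inert to the acetylide up to rt, so no excess is needed) gives 10-chlorodec-5-ynoic acid F4. Finkelstein exchange (NaI, butanone, reflux) gives 10-iododec-5-ynoic acid F5. F5 is deprotonated with MeMgCl to chloromagnesium 10-iododec-5-ynoate F6, which is coupled with Grignard reagent 9 under the conditions of step 3 to give 11.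

Step 1. A second furyl anion may substitute the remaining bromide, and the SN2 reaction of the heteroaryllithium may be slow, leaving a mixture of dibromide, monobromide and bis-furyl product that is hard to separate. The fallback sets out from 3 (formed from 1 as before) and comes back at 4. Commercial 9-bromononan-1-ol (OCCCCCCCCCBr) is silylated (TBSCl, imidazole, DMF) to (9-bromononyloxy)(tert-butyl)dimethylsilane F7. Alkylation of 3 with F7 (THF, −78 °C → rt) gives tert-butyl{[9-(furan-2-yl)nonyl]oxy}dimethylsilane F8. Desilylation (TBAF, THF, rt) gives 9-(furan-2-yl)nonan-1-ol F9. Appel bromination (CBr4, PPh3, CH2Cl2, 0 °C) should give 4.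

**Further compounds**
F1 | step 3 | methyl 10-bromodec-5-ynoate | COC(=O)CCCC#CCCCCBr
F2 | step 3 | [9-(furan-2-yl)nonyl]zinc bromide | Br[Zn]CCCCCCCCCc1ccco1
F3 | step 3 | methyl 19-(furan-2-yl)nonadec-5-ynoate | COC(=O)CCCC#CCCCCCCCCCCCCCc1ccco1
F4 | step 2 | 10-chlorodec-5-ynoic acid | OC(=O)CCCC#CCCCCCl
F5 | step 2 | 10-iododec-5-ynoic acid | OC(=O)CCCC#CCCCCI
F6 | step 2 | chloromagnesium 10-iododec-5-ynoate | Cl[Mg]OC(=O)CCCC#CCCCCI
F7 | step 1 | (9-bromononyloxy)(tert-butyl)dimethylsilane | CC(C)(C)[Si](C)(C)OCCCCCCCCCBr
F8 | step 1 | tert-butyl{[9-(furan-2-yl)nonyl]oxy}dimethylsilane | CC(C)(C)[Si](C)(C)OCCCCCCCCCc1ccco1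
F9 | step 1 | 9-(furan-2-yl)nonan-1-ol | OCCCCCCCCCc1ccco1
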